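## Structural features

The target is built from two aromatic rings joined through one ketone carbon: a benzene ring (ring A) and a 1H-pyrrole (ring B). Ring A carries four contiguous substituents: the ketone at C1, hydroxyls at C2 and C4, and a saturated 4-methylpentyl chain at C3 between them, so only C5 and C6 bear hydrogen. Ring B is attached to the ketone through C2, keeps a free N–H and a C3–H, and bears chlorine at C4 and C5. There is no stereocentre and no double-bond geometry, so no stereocentres stand next to each other and the problem is purely one of regiochemistry. The fragile parts are the electron-rich resorcinol (oxidation, electrophilic attack at C5), the N–H, and the two C–Cl bonds, which would not tolerate hydrogenolysis, dissolving metals or ultraviolet light. The real difficulty is threefold: the crowded 1,2,3,4-pattern of ring A, exclusive attachment of the carbonyl to C2 of ring B, and chlorination of ring B without touching ring A. The key step uses the fact that the ketone carbon sits on C2 of ring B, directly beside N1: an aroyl group placed on N1 can be moved by one atom to C2 once that carbon is metalated.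

## Logic of the disconnections

18 to 16. The two phenolic O–H bonds are traced back to O–CH3 bonds. Free phenols would quench every organometallic used earlier, would be acylated during the amide formation, and would make ring A the most nucleophilic site during chlorination. The gain is a neutral, non-acidic ring A for the whole sequence. The forward step must cleave two aryl methyl ethers without harming the C–Cl bonds or the ketone, which points to a boron Lewis acid and excludes reductive methods.

16 to 14. The C4–Cl and C5–Cl bonds of ring B are cut. With the acyl group at C2, electrophiles are directed to C4 and C5, and placing halogenation after all carbanion chemistry removes any risk of metal–halogen exchange. The gain is an unsubstituted ring B. The forward step requires ring B to react faster than C5 of ring A and to stop at two chlorines.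

14 to 11. The bond between the ketone carbon and C2 of ring B is cut and the carbonyl is reattached to N1. Acylation on nitrogen involves no positional choice, and the N-acyl group then acidifies and marks the neighbouring C2–H. A three-way regiochemical problem (N, C2, C3) becomes an isomerisation of a compound that is made unambiguously. The forward step needs a base strong enough to metalate C2 but too hindered to attack the amide carbonyl and too weak to metalate ring A or the benzylic CH2.

11 to 7 and 8. The N–C(=O) bond is cut. Ring B becomes the parent heterocycle 8 and ring A an ordinary benzoic acid 7, activated as 9. The forward step requires the ambident anion 10 to react at nitrogen, and 9 to be formed under conditions that spare the ethers.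

7 to 5. The bond from C1 of ring A to the carboxyl carbon is cut. A bromine at C1 is the equivalent of the aryl carbanion 6, so the carboxyl carbon can come from a one-carbon electrophile. The forward step requires halogen–metal exchange to outrun all side reactions at low temperature.

5 to 4. The C1–Br bond is cut. In 4 the two positions ortho and para to the methoxy groups are equivalent by symmetry, so electrophilic bromination has only one possible monobromide. The forward step only has to stop after one bromine.

4 to 1 and 2. The bond from ring A to the first CH2 of the side chain is cut. The carbon between the two methoxy groups of 1 is the most readily metalated, giving 3, and the entire side chain arrives in 2. All carbons of ring A and the chain then come from two commercial compounds. The forward step requires substitution on 2 to outrun elimination.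

## Other disconnections considered

Alternative 1: The cut goes through ring A at C1–C2 and C5–C6. It divides the ring into a four-carbon diene A1 (1-methoxy-2-(4-methylpentyl)-1,3-bis(trimethylsilyloxy)buta-1,3-diene), which carries both oxygens and the side chain, and a two-carbon ynone A2 (the N-Boc-protected 4,5-dichloropyrrol-2-yl ethynyl ketone).
- Forward key step: a [4+2] cycloaddition of A1 to A2, followed by loss of the methoxy group and desilylation, would give the N-Boc compound A3. The carbamate would then be removed.
- In favour: the route is convergent. The polarity match (nucleophilic CH2 terminus of A1 to the β-carbon of A2, ketene-acetal carbon to the α-carbon) places the hydroxyls ortho and para to the ketone with the chain between them.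
- Where it is better than the chosen plan: the phenols emerge free, so no ether cleavage is needed, and the chlorines arrive with the pyrrole fragment, so no electrophilic chlorination is run next to an electron-rich arene.
- Against: A2 is a highly electrophilic terminal ynone on an N-acylated pyrrole and is prone to conjugate addition, polymerisation and carbamate transfer. A1 is a hydrolytically labile, tetrasubstituted bis-silyl enol ether whose 2-alkyl group slows cycloaddition. A stepwise Michael addition followed by aldol closure onto the ketone is a competing manifold that would consume the ketone carbonyl and give a salicylate-type arene instead of A3.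
- Comparison: the alternative constructs ring A by a pericyclic reaction, whereas the chosen plan inherits ring A from a commercial arene and forms one C–C bond by polar acyl transfer. The total number of operations is about equal (two for A1, three or four for A2, the annulation and the deprotection). The longest linear sequence is shorter, which is a point in its favour. Each fragment is more delicate than any intermediate of the chosen plan.

Alternative 2: The cut is the bond from C3 of ring A to the side-chain CH2, traced back to the 4-O-allyl ether A4.
- Forward key step: a thermal [3,3]-sigmatropic shift of A4 in a high-boiling aniline solvent, followed by tautomerisation, would give the 3-allyl resorcinol A5.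
- In favour: the hydrogen bond between the C2 hydroxyl and the ketone fixes the bond order in ring A, so the allyl group should prefer C3 over C5. The step needs no reagent and is fully atom-economical.
- Where it is equal or better: the key step is operationally simpler than the chosen one, and the route needs no cryogenic organolithium chemistry.
- Against: only three of the six side-chain carbons are delivered. The chain would have to be completed by olefin cross-metathesis and the double bond then saturated, and hydrogenation over Pd/C endangers both C–Cl bonds. The C3/C5 preference is not absolute. At about 200 °C the ortho-allylphenol can cyclise to a dihydrobenzofuran. A4 already contains the aryl pyrrolyl ketone and the dichloropyrrole, so the ketone–pyrrole bond, the chlorination and a selective 4-O-allylation would all still have to be solved beforehand.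
- Comparison: this route addresses the side chain and leaves the central ketone–pyrrole bond open, while the chosen plan installs the complete chain in its first step and addresses the ketone directly. The chosen plan is ahead on step economy by at least two steps after the key step.

Alternative 3: The cut is the N–C2 bond of ring B together with the ketone oxygen, traced back to the six-membered N-oxide A6 (2,3-dichloro-6-aryl-pyridine 1-oxide with the aryl group of 16).
- Forward key step: irradiation of A6 with Cu(OTf)2 (divalent copper) would move oxygen from nitrogen to the aryl-bearing ring carbon and bond nitrogen to the neighbouring carbon, contracting the ring to the acylpyrrole A7.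
- In favour: A7 has the same structure as 16, so the route would join the chosen plan at its last step. The aryl–pyridine bond could be made from 5 by a routine cross-coupling.
- Where it is equal or better: the chlorines are in place before the ring is formed, which is better than the chosen plan on chlorination selectivity. The step count is about the same.
- Against: N-oxidation of a pyridine flanked by an aryl group and a chlorine at both α-positions is difficult. The excited N-oxide can isomerise towards either α-carbon, deoxygenate, or give hydroxypyridines. The C–Cl bonds and the dimethoxyarene are themselves photolabile, and photochemistry limits scale.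
- Comparison: both routes form the same ketone-to-C2 connection. The alternative does so through excited-state valence isomerisation with uncertain direction. The chosen plan does so in the ground state at a site fixed by C–H acidity.

Key step: step 5

Remark on the chemistry: the target is achiral. The structures of 11 and 14 were checked atom by atom against the target and need no correction. Methyl ethers are kept as the phenol protection because they tolerate n-BuLi, oxalyl chloride, LiN(SiMe3)2 at 100 °C and SO2Cl2. Formation of the acid chloride and the N-acylation are run as one telescoped step.

## Route

Step 1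
Reactants: 1 1,3-dimethoxybenzene; 2 1-bromo-4-methylpentane
Product: 4 1,3-dimethoxy-2-(4-methylpentyl)benzene, via 2-lithio-1,3-dimethoxybenzene 3 (not isolated)
Conditions: n-BuLi (1.1 equiv), THF, 0 °C → rt; then 2 (1.2 equiv), 0 → 60 °C
Reagents that add atoms: none
Why: Directed ortho-metalation: the two methoxy groups jointly direct n-BuLi to C2 of 1, and the aryllithium 3 is then alkylated by the unbranched primary bromide 2 in an SN2 reaction. Warming in THF drives the slow C-alkylation of the hindered carbanion.

Step 2
Reactants: 4 1,3-dimethoxy-2-(4-methylpentyl)benzene
Product: 5 1-bromo-2,4-dimethoxy-3-(4-methylpentyl)benzene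
Conditions: N-bromosuccinimide (1.0 equiv), MeCN, 0 °C → rt
Reagents that add atoms: N-bromosuccinimide, O=C1CCC(=O)N1Br
Why: Electrophilic aromatic bromination. C4 and C6 of 4 are equivalent and each is para to one methoxy and ortho to the other, whereas C5 is meta to both, so one equivalent should give a single monobromide.

Step 3
Reactants: 5 1-bromo-2,4-dimethoxy-3-(4-methylpentyl)benzene
Product: 7 2,4-dimethoxy-3-(4-methylpentyl)benzoic acid, via aryllithium 6 (not isolated)
Conditions: n-BuLi (1.05 equiv), THF, −78 °C; CO2 (g), −78 °C → rt; aq. HCl
Reagents that add atoms: carbon dioxide, O=C=O
Why: Lithium–bromine exchange followed by carboxylation. At −78 °C the exchange is far faster than coupling of 6 with the 1-bromobutane formed, and CO2 traps the aryllithium at the carbon that bromine had marked.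

Step 4
Reactants: 7 2,4-dimethoxy-3-(4-methylpentyl)benzoic acid; 8 1H-pyrrole
Product: 11 [2,4-dimethoxy-3-(4-methylpentyl)phenyl](1H-pyrrol-1-yl)methanone, via aroyl chloride 9 (not isolated), via sodium pyrrolide 10 (not isolated)
Conditions: (COCl)2, DMF (cat.), CH2Cl2, 0 °C → rt, evaporate; separately 8, NaH, THF, 0 °C; then 9 in THF, 0 °C → rt
Reagents that add atoms: none
Why: Vilsmeier-type activation with catalytic DMF converts the acid into chloride 9 without touching the methyl ethers. The ionic sodium pyrrolide 10 in THF is acylated at nitrogen, the site of highest charge, to give the N-acylpyrrole.

Step 5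
Reactants: 11 [2,4-dimethoxy-3-(4-methylpentyl)phenyl](1H-pyrrol-1-yl)methanone
Product: 14 [2,4-dimethoxy-3-(4-methylpentyl)phenyl](1H-pyrrol-2-yl)methanone, via C2-lithiated N-aroylpyrrole 12 (not isolated), via lithium 2-aroylpyrrolide 13 (not isolated)
Conditions: LiN(SiMe3)2 (3 equiv), toluene, 100 °C; then aq. NH4Cl
Reagents that add atoms: none
Why: This is an anionic Fries-type N-to-C2 acyl migration, the pyrrole counterpart of the anionic ortho-Fries rearrangement of aryl carbamates. LiN(SiMe3)2 reversibly removes the C2–H of 11, the most acidic C–H in the molecule because it lies beside the ring nitrogen, is acidified by the N-acyl group and can hold lithium against the carbonyl oxygen, giving 12. The C2 carbanion of 12 then attacks an N-acyl carbonyl, either its own in a 1,2-shift or, more probably, that of a second molecule of 11 in a chain of acyl transfers, and collapse of the tetrahedral adduct releases a pyrrolide nitrogen. All pathways converge on the conjugated lithium 2-aroylpyrrolide 13, whose stability should make the sequence irreversible, and NH4Cl work-up gives 14. One C–C bond is formed, no ring is closed and no stereocentre is created, so neither a mode of closure nor stereocontrol is at issue. The selectivity needed is C2 over C3 and over ring A: C3–H lacks the adjacent nitrogen and the carbonyl contact, H5, H6 and the benzylic CH2 of ring A are far too weakly acidic for a silylamide, and the hindered base should not displace methoxide or add to the carbonyl. The lithium counter-ion in non-polar toluene matters, because the potassium amide would be expected to metalate the solvent and divert the aroyl group into benzylic acylation of toluene.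

Step 6
Reactants: 14 [2,4-dimethoxy-3-(4-methylpentyl)phenyl](1H-pyrrol-2-yl)methanone
Product: 16 (4,5-dichloro-1H-pyrrol-2-yl)[2,4-dimethoxy-3-(4-methylpentyl)phenyl]methanone, via 4-chloropyrrole ketone 15 (not isolated)
Conditions: SO2Cl2 (2.05 equiv), CH2Cl2, 0 °C → rt
Reagents that add atoms: sulfuryl chloride, O=S(=O)(Cl)Cl
Why: Electrophilic aromatic chlorination. The 2-acyl group deactivates C3 and leaves C4 (giving 15) and then C5 as the most nucleophilic positions, and ring B stays much more reactive than ring A, whose only open activated position C5 is damped by conjugation of the C4 methoxy with the para carbonyl. Two equivalents at low temperature should stop the reaction at the dichloride.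

Step 7
Reactants: 16 (4,5-dichloro-1H-pyrrol-2-yl)[2,4-dimethoxy-3-(4-methylpentyl)phenyl]methanone
Product: 18 (4,5-dichloro-1H-pyrrol-2-yl)[2,4-dihydroxy-3-(4-methylpentyl)phenyl]methanone, via bis(dibromoboryl) ether 17 (not isolated)
Conditions: BBr3 (5 equiv), CH2Cl2, −78 °C → rt; then H2O, 0 °C
Reagents that add atoms: none
Why: Lewis acid-mediated aryl methyl ether cleavage. BBr3 coordinates each methoxy oxygen and bromide removes the methyl group by SN2, the ortho ether being assisted by chelation to the ketone, and water hydrolyses the aryloxyboranes 17. The C–Cl bonds, the ketone and the saturated chain are inert to BBr3.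

## Compound list

1 | 1,3-dimethoxybenzene | COc1cccc(OC)c1 | starting material
2 | 1-bromo-4-methylpentane | CC(C)CCCBr | starting material
3 | (2,6-dimethoxyphenyl)lithium | COc1cccc(OC)c1[Li] | intermediate (not isolated)
4 | 1,3-dimethoxy-2-(4-methylpentyl)benzene | COc1cccc(OC)c1CCCC(C)C | intermediate
5 | 1-bromo-2,4-dimethoxy-3-(4-methylpentyl)benzene | COc1ccc(Br)c(OC)c1CCCC(C)C | intermediate
6 | [2,4-dimethoxy-3-(4-methylpentyl)phenyl]lithium | COc1ccc([Li])c(OC)c1CCCC(C)C | intermediate (not isolated)
7 | 2,4-dimethoxy-3-(4-methylpentyl)benzoic acid | COc1ccc(C(=O)O)c(OC)c1CCCC(C)C | intermediate
8 | 1H-pyrrole | c1cc[nH]c1 | starting material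
9 | 2,4-dimethoxy-3-(4-methylpentyl)benzoyl chloride | COc1ccc(C(=O)Cl)c(OC)c1CCCC(C)C | intermediate (not isolated)
10 | sodium pyrrol-1-ide | [Na+].c1cc[n-]c1 | intermediate (not isolated)
11 | [2,4-dimethoxy-3-(4-methylpentyl)phenyl](1H-pyrrol-1-yl)methanone | CC(C)CCCc1c(OC)ccc(C(=O)n2cccc2)c1OC | intermediate
12 | {1-[2,4-dimethoxy-3-(4-methylpentyl)benzoyl]-1H-pyrrol-2-yl}lithium | CC(C)CCCc1c(OC)ccc(C(=O)n2cccc2[Li])c1OC | intermediate (not isolated)
13 | lithium 2-[2,4-dimethoxy-3-(4-methylpentyl)benzoyl]pyrrol-1-ide | [Li+].CC(C)CCCc1c(OC)ccc(C(=O)c2ccc[n-]2)c1OC | intermediate (not isolated)
14 | [2,4-dimethoxy-3-(4-methylpentyl)phenyl](1H-pyrrol-2-yl)methanone | CC(C)CCCc1c(OC)ccc(C(=O)c2ccc[nH]2)c1OC | intermediate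
15 | (4-chloro-1H-pyrrol-2-yl)[2,4-dimethoxy-3-(4-methylpentyl)phenyl]methanone | CC(C)CCCc1c(OC)ccc(C(=O)c2cc(Cl)c[nH]2)c1OC | intermediate (not isolated)
16 | (4,5-dichloro-1H-pyrrol-2-yl)[2,4-dimethoxy-3-(4-methylpentyl)phenyl]methanone | CC(C)CCCc1c(OC)ccc(C(=O)c2cc(Cl)c(Cl)[nH]2)c1OC | intermediate
17 | (4,5-dichloro-1H-pyrrol-2-yl)[2,4-bis(dibromoboryloxy)-3-(4-methylpentyl)phenyl]methanone | CC(C)CCCc1c(OB(Br)Br)ccc(C(=O)c2cc(Cl)c(Cl)[nH]2)c1OB(Br)Br | intermediate (not isolated)
18 | (4,5-dichloro-1H-pyrrol-2-yl)[2,4-dihydroxy-3-(4-methylpentyl)phenyl]methanone | CC(C)CCCc1c(O)ccc(C(=O)c2cc(Cl)c(Cl)[nH]2)c1O | target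

## Step count and risk assessment

Total step count: 7. Longest linear sequence: 7 steps, from 1 to 18; 2 and 8 enter as commercial reagents.

Step 5 (key step). The most likely failure is diversion of the acyl transfer: the silylamide could attack the activated amide carbonyl and expel pyrrolide, or the transfer chain could stall because the carbonyl is flanked by an ortho methoxy group, leaving mixtures of unrearranged and deacylated material. The fallback forms the same C–C bond by direct C-acylation and sets out from 9 (made from 7 as in the first stage of step 4) and 8. Treating 8 with EtMgBr in Et2O would give pyrrol-1-ylmagnesium bromide F1, whose covalent N–Mg bond directs acid chlorides to carbon. Addition of 9 in Et2O/toluene at 0 °C should then acylate C2 and return to the route at 14, bypassing 11.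

Step 1. Substitution on 2 by the hindered aryllithium 3 is slow, so E2 elimination of 2 and proton quench of 3 may compete and leave 1 unconsumed. The fallback sets out from 3 and replaces the alkylation by a carbonyl addition. Adding 4-methylpentanal (CC(C)CCC=O) at −78 °C should give 1-(2,6-dimethoxyphenyl)-4-methylpentan-1-ol F2. Ionic deoxygenation with Et3SiH and CF3CO2H in CH2Cl2, helped by the two ortho methoxy groups that stabilise the benzylic cation, would return to the route at 4.

Step 4. Acylation of the ambident pyrrolide at carbon instead of nitrogen, slow reaction of the electron-rich ortho-substituted aroyl chloride, and hydrolysis of the activated amide during work-up are the likely problems. The fallback builds ring B on the amide nitrogen and sets out from 9. Aqueous ammonia would give 2,4-dimethoxy-3-(4-methylpentyl)benzamide F3. A Clauson–Kaas condensation of F3 with 2,5-dimethoxytetrahydrofuran (COC1CCC(OC)O1) in AcOH at reflux would return to the route at 11.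

Step 6. Chlorination may fail to stop cleanly at two chlorines on ring B, or may compete at C5 of ring A, which is ortho and para to the two methoxy groups. The fallback keeps the key step, changes the order of events and the phenol protection during chlorination, and sets out from 14. BBr3 in CH2Cl2 would give [2,4-dihydroxy-3-(4-methylpentyl)phenyl](1H-pyrrol-2-yl)methanone F4. Ac2O and pyridine would give the electron-poor diacetate 2-(4-methylpentyl)-4-(1H-pyrrole-2-carbonyl)-1,3-phenylene diacetate F5, in which ring A is deactivated towards electrophiles. SO2Cl2 (two equivalents) would then chlorinate only ring B to give 4-(4,5-dichloro-1H-pyrrole-2-carbonyl)-2-(4-methylpentyl)-1,3-phenylene diacetate F6. K2CO3 in MeOH at 0 °C would remove the acetates and return to the route at 18.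

## Further compounds

F1 | step 5 | pyrrol-1-ylmagnesium bromide | Br[Mg]n1cccc1
F2 | step 1 | 1-(2,6-dimethoxyphenyl)-4-methylpentan-1-ol (racemic) | COc1cccc(OC)c1C(O)CCC(C)C
F3 | step 4 | 2,4-dimethoxy-3-(4-methylpentyl)benzamide | COc1ccc(C(N)=O)c(OC)c1CCCC(C)C
F4 | step 6 | [2,4-dihydroxy-3-(4-methylpentyl)phenyl](1H-pyrrol-2-yl)methanone | CC(C)CCCc1c(O)ccc(C(=O)c2ccc[nH]2)c1O
F5 | step 6 | 2-(4-methylpentyl)-4-(1H-pyrrole-2-carbonyl)-1,3-phenylene diacetate | CC(C)CCCc1c(OC(C)=O)ccc(C(=O)c2ccc[nH]2)c1OC(C)=O
F6 | step 6 | 4-(4,5-dichloro-1H-pyrrole-2-carbonyl)-2-(4-methylpentyl)-1,3-phenylene diacetate | CC(C)CCCc1c(OC(C)=O)ccc(C(=O)c2cc(Cl)c(Cl)[nH]2)c1OC(C)=O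
A1 | alternative 1 | 1-methoxy-2-(4-methylpentyl)-1,3-bis[(trimethylsilyl)oxy]buta-1,3-diene (geometry of the C1=C2 bond not defined) | COC(O[Si](C)(C)C)=C(CCCC(C)C)C(=C)O[Si](C)(C)C
A2 | alternative 1 | tert-butyl 2,3-dichloro-5-propioloyl-1H-pyrrole-1-carboxylate | C#CC(=O)c1cc(Cl)c(Cl)n1C(=O)OC(C)(C)C
A3 | alternative 1 | tert-butyl 2,3-dichloro-5-[2,4-dihydroxy-3-(4-methylpentyl)benzoyl]-1H-pyrrole-1-carboxylate | CC(C)CCCc1c(O)ccc(C(=O)c2cc(Cl)c(Cl)n2C(=O)OC(C)(C)C)c1O
A4 | alternative 2 | [4-(allyloxy)-2-hydroxyphenyl](4,5-dichloro-1H-pyrrol-2-yl)methanone | C=CCOc1ccc(C(=O)c2cc(Cl)c(Cl)[nH]2)c(O)c1
A5 | alternative 2 | (3-allyl-2,4-dihydroxyphenyl)(4,5-dichloro-1H-pyrrol-2-yl)methanone | C=CCc1c(O)ccc(C(=O)c2cc(Cl)c(Cl)[nH]2)c1O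
A6 | alternative 3 | 2,3-dichloro-6-[2,4-dimethoxy-3-(4-methylpentyl)phenyl]pyridine 1-oxide | CC(C)CCCc1c(OC)ccc(-c2ccc(Cl)c(Cl)[n+]2[O-])c1OC
A7 | alternative 3 | (4,5-dichloro-1H-pyrrol-2-yl)[2,4-dimethoxy-3-(4-methylpentyl)phenyl]methanone (same structure as 16) | CC(C)CCCc1c(OC)ccc(C(=O)c2cc(Cl)c(Cl)[nH]2)c1OC
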